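## Retrosynthetic overview

- Tetralin numbering is used: C1 carries the guaiacyl ring, C2 and C3 carry the hydroxymethyl carbons C9 and C10, C4 is the CH2, ring A is the benzo ring and ring B the carbocycle; the target is all-trans (1R,2S,3S).
- The strategy rests on two facts: the OH of the pendant ring is para to C1, so C1 can become the exocyclic carbon of a para-quinone methide; and C2 is alpha to C9, so C9 at the aldehyde level makes C2 an enamine nucleophile. The C1–C2 bond is therefore the last skeletal bond made, and it closes ring B.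
- The cyclization substrate 16 is built from a Stobbe condensation (C3=C4, with C9 and C10 from dimethyl succinate) on a ring A aldehyde, whose C1–C8a bond comes from the aryllithium of 2-bromo-O-benzylsyringaldehyde acetal and O-silylvanillin. The C1 oxygen is carried as a methyl ether: the free carbinol would close onto the ortho aldehyde as a lactol and later add to the acrylate, and the acid of the key step ionizes the ether directly.
- After ring closure, i-Bu2AlH gives the C9/C10 diol, a hydroxyl-directed hydrogenation of C3=C4 sets C3, and hydrogenolysis frees the C7 phenol.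
- Ring order: ring A (syringaldehyde) and the pendant ring (vanillin) are bought; ring B is the only ring formed (step 11).

Key step: step 11

Remark: the diarylmethyl carbon made in step 5 is formed racemic and is carried as a mixture of epimers (8–10, 12–16), because it becomes planar in 17.

## Route

Step 1
Reactants: 1 syringaldehyde
Product: 2 4-(benzyloxy)-3,5-dimethoxybenzaldehyde
Conditions: BnBr, K2CO3, DMF, 60 °C
Reagents that add atoms: benzyl bromide, BrCc1ccccc1
Why: Williamson ether synthesis on the phenoxide, which protects the future C7 hydroxyl in a form that survives organolithium, alkoxide, hydride and fluoride steps and leaves by hydrogenolysis at the end.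

Step 2
Reactants: 2 4-(benzyloxy)-3,5-dimethoxybenzaldehyde
Product: 3 4-(benzyloxy)-2-bromo-3,5-dimethoxybenzaldehyde
Conditions: NBS, MeCN, rt, dark
Reagents that add atoms: N-bromosuccinimide, O=C1CCC(=O)N1Br
Why: electrophilic aromatic bromination at the only free position type of the trialkoxy ring (ortho and para to methoxy groups), the unactivated benzyl ring being left alone under ionic conditions.

Step 3
Reactants: 3 4-(benzyloxy)-2-bromo-3,5-dimethoxybenzaldehyde
Product: 4 2-(benzyloxy)-4-bromo-5-(dimethoxymethyl)-1,3-dimethoxybenzene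
Conditions: HC(OMe)3, MeOH, TsOH·H2O (cat.), rt; Et3N quench
Reagents that add atoms: trimethyl orthoformate, COC(OC)OC; methanol, CO
Why: acid-catalysed acetalization driven by the orthoformate masks the aldehyde against the organolithium of step 5.

Step 4
Reactants: 5 vanillin
Product: 6 3-methoxy-4-(triisopropylsilyloxy)benzaldehyde
Conditions: TIPSCl, imidazole, DMF, rt
Reagents that add atoms: triisopropylsilyl chloride, CC(C)[Si](Cl)(C(C)C)C(C)C
Why: imidazole-promoted O-silylation of the phenol; the triisopropylsilyl ether is the aryl silyl ether most resistant to organolithium and hindered alkoxide, and it leaves with buffered fluoride.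

Step 5
Reactants: 4 2-(benzyloxy)-4-bromo-5-(dimethoxymethyl)-1,3-dimethoxybenzene; 6 3-methoxy-4-(triisopropylsilyloxy)benzaldehyde
Product: 9 [3-(benzyloxy)-6-(dimethoxymethyl)-2,4-dimethoxyphenyl][3-methoxy-4-(triisopropylsilyloxy)phenyl]methyl methyl ether (racemic), via aryllithium 7 (not isolated), via lithium alkoxide 8 (not isolated)
Conditions: n-BuLi, THF, −78 °C; then 6; then MeI, DMPU, −78 °C to rt
Reagents that add atoms: iodomethane, CI; n-butyllithium, [Li]CCCC (lithium of 7 and 8 only)
Why: bromine–lithium exchange, 1,2-addition of the aryllithium to the aldehyde (C1–C8a bond, new centre racemic and erased later) and in-flask Williamson methylation of the lithium alkoxide, which caps the C1 oxygen before the ortho aldehyde is unmasked.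

Step 6
Reactants: 9 [3-(benzyloxy)-6-(dimethoxymethyl)-2,4-dimethoxyphenyl][3-methoxy-4-(triisopropylsilyloxy)phenyl]methyl methyl ether
Product: 10 4-(benzyloxy)-3,5-dimethoxy-2-{methoxy[3-methoxy-4-(triisopropylsilyloxy)phenyl]methyl}benzaldehyde
Conditions: PPTS (cat.), acetone/H2O, rt
Reagents that add atoms: water, O
Why: mild acid-catalysed acetal hydrolysis, which for an aryl dimethyl acetal should be much faster than ionization of the benzhydryl methyl ether while the phenol is still silylated, and the capped C1 oxygen cannot form a lactol.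

Step 7
Reactants: 10 4-(benzyloxy)-3,5-dimethoxy-2-{methoxy[3-methoxy-4-(triisopropylsilyloxy)phenyl]methyl}benzaldehyde; 11 dimethyl succinate
Product: 13 (E)-4-{4-(benzyloxy)-3,5-dimethoxy-2-[methoxy(3-methoxy-4-triisopropylsilyloxyphenyl)methyl]phenyl}-3-(methoxycarbonyl)but-3-enoic acid, via paraconate lactone 12 (not isolated)
Conditions: t-BuOK, t-BuOH/THF, rt; cold 1 M HCl work-up
Reagents that add atoms: none
Why: Stobbe condensation, in which aldol addition, lactonization to the paraconate and E1cB ring opening give the half-ester with the acid on the CH2 arm and the (E) alkene (ring A cis to that arm), the hindered alkoxide sparing the aryl silyl ether.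

Step 8
Reactants: 13 (E)-half-ester
Product: 14 methyl (E)-2-{[4-(benzyloxy)-3,5-dimethoxy-2-{methoxy[3-methoxy-4-(triisopropylsilyloxy)phenyl]methyl}phenyl]methylidene}-4-hydroxybutanoate
Conditions: BH3·SMe2, THF, 0 °C to rt; H2O quench, neutral work-up
Reagents that add atoms: none
Why: chemoselective borane reduction of the carboxylic acid through its acyloxyborane, which leaves the conjugated ester and the electron-poor trisubstituted alkene alone; the hydroxy ester is kept neutral and used at once so that it does not lactonize.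

Step 9
Reactants: 14 hydroxy ester
Product: 15 methyl (E)-2-{[4-(benzyloxy)-3,5-dimethoxy-2-{methoxy[3-methoxy-4-(triisopropylsilyloxy)phenyl]methyl}phenyl]methylidene}-4-oxobutanoate
Conditions: Dess–Martin periodinane, pyridine, CH2Cl2, 0 °C to rt
Reagents that add atoms: none
Why: Dess–Martin oxidation of the primary alcohol under buffered, non-basic conditions, which should not move the C3=C4 alkene out of conjugation with ring A and cannot touch the still-masked phenol.

Step 10
Reactants: 15 silyl-protected aldehyde
Product: 16 methyl (E)-2-{[4-(benzyloxy)-2-[(4-hydroxy-3-methoxyphenyl)(methoxy)methyl]-3,5-dimethoxyphenyl]methylidene}-4-oxobutanoate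
Conditions: Bu4NF, AcOH (1:1), THF, 0 °C
Reagents that add atoms: none
Why: fluoride cleavage of the aryl silyl ether, buffered with acetic acid so that the aldehyde neither enolizes nor condenses, and under which methoxide is too poor a leaving group for the quinone methide to form prematurely.

Step 11
Reactants: 16 methyl (E)-2-{[4-(benzyloxy)-2-[(4-hydroxy-3-methoxyphenyl)(methoxy)methyl]-3,5-dimethoxyphenyl]methylidene}-4-oxobutanoate
Product: 19 methyl (1R,2S)-7-(benzyloxy)-2-formyl-1-(4-hydroxy-3-methoxyphenyl)-6,8-dimethoxy-1,2-dihydronaphthalene-3-carboxylate, via quinone methide 17 (not isolated), via quinone methide dienamine 18 (not isolated)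
Conditions: (S)-2-[diphenyl(triethylsilyloxy)methyl]pyrrolidine (20 mol %), (PhO)2P(O)OH (40 mol %), toluene (0.01 M), 0 °C to rt
Reagents that add atoms: none
Why: Proposed new method: diphenyl phosphate protonates the methoxy group of 16 and the para-hydroxyl expels methanol, so both ether epimers give one planar para-quinone methide 17, while the amine condenses with the aldehyde to the (E)-dienamine 18, whose alpha-carbon C2 adds to the exocyclic carbon C1 with irreversible rearomatization to the phenol and hydrolysis of the iminium to 19; the closest known reaction types are the diarylprolinol silyl ether-catalysed 1,6-addition of aldehydes to preformed para-quinone methides, the acid generation of such methides from 4-hydroxybenzyl alcohols and ethers, and the enamine alkylation of aldehydes with stabilized benzhydryl cations. Ring B closes in the 6-(enolexo)-exo-trig mode, and attack through the gamma-carbon C4 is excluded because it would make a four-membered ring. The two ortho substituents turn ring A out of the methide plane, so that the C1 p-orbital points within the plane of ring A at C2, which the (E)-alkene holds on the same side. C2 is set by the catalyst, whose diphenyl(silyloxy)methyl group shields one face of the enamine so that C1 is met on the Si face of C2 (2S). C1 is set relative to C2 in the ring-forming transition state, where the quinoid ring and the amine-bearing C9 take opposite faces of the forming ring, which gives the trans (1R,2S) arrangement that also keeps the aryl group pseudoaxial and clear of the C8 methoxy group. The step needs the enamine pathway to outrun acid-catalysed closure through the achiral dienol and needs the alpha-branched product aldehyde to escape re-enolization, for which the far higher nucleophilicity of the enamine, the low temperature and the slow enamine formation of alpha-branched aldehydes with this hindered amine are relied on.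

Step 12
Reactants: 19 dihydronaphthalene aldehyde ester
Product: 20 (1R,2S)-[7-(benzyloxy)-1-(4-hydroxy-3-methoxyphenyl)-6,8-dimethoxy-1,2-dihydronaphthalene-2,3-diyl]dimethanol
Conditions: i-Bu2AlH (6 equiv), CH2Cl2, −78 to 0 °C; Rochelle salt work-up
Reagents that add atoms: none
Why: 1,2-reduction of the aldehyde and of the conjugated ester by i-Bu2AlH at low temperature gives the C9/C10 diol and removes the epimerizable aldehyde before C2 can drift.

Step 13
Reactants: 20 dihydronaphthalene diol
Product: 21 (1R,2S,3S)-[7-(benzyloxy)-1-(4-hydroxy-3-methoxyphenyl)-6,8-dimethoxy-1,2,3,4-tetrahydronaphthalene-2,3-diyl]dimethanol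
Conditions: [Ir(cod)(PCy3)(py)]PF6 (10 mol %), H2 (1 atm), CH2Cl2, rt
Reagents that add atoms: none
Why: hydroxyl-directed homogeneous hydrogenation, in which the cationic iridium binds the C9 hydroxyl (held on the face of ring B opposite the C1 aryl group) and delivers both hydrogens to that face of C3=C4, so that C10 ends trans to C9 (3S); the in-plane C10 hydroxyl can join the same chelate only on that face.

Step 14
Reactants: 21 tetralin benzyl ether
Product: 22 (1R,2S,3S)-1-(4-hydroxy-3-methoxyphenyl)-2,3-bis(hydroxymethyl)-6,8-dimethoxy-1,2,3,4-tetrahydronaphthalen-7-ol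
Conditions: H2 (1 atm), Pd/C, MeOH/EtOAc, rt
Reagents that add atoms: none
Why: hydrogenolysis of the aryl benzyl ether over Pd/C, with no other reducible group left and no stereocentre at risk.

## Compound list

1 | syringaldehyde | COc1cc(C=O)cc(OC)c1O | starting material
2 | 4-(benzyloxy)-3,5-dimethoxybenzaldehyde | COc1cc(C=O)cc(OC)c1OCc1ccccc1 | intermediate
3 | 4-(benzyloxy)-2-bromo-3,5-dimethoxybenzaldehyde | COc1cc(C=O)c(Br)c(OC)c1OCc1ccccc1 | intermediate
4 | 2-(benzyloxy)-4-bromo-5-(dimethoxymethyl)-1,3-dimethoxybenzene | COc1cc(C(OC)OC)c(Br)c(OC)c1OCc1ccccc1 | intermediate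
5 | vanillin | COc1cc(C=O)ccc1O | starting material
6 | 3-methoxy-4-(triisopropylsilyloxy)benzaldehyde | COc1cc(C=O)ccc1O[Si](C(C)C)(C(C)C)C(C)C | intermediate
7 | [3-(benzyloxy)-6-(dimethoxymethyl)-2,4-dimethoxyphenyl]lithium | COc1cc(C(OC)OC)c([Li])c(OC)c1OCc1ccccc1 | intermediate
8 | lithium [3-(benzyloxy)-6-(dimethoxymethyl)-2,4-dimethoxyphenyl][3-methoxy-4-(triisopropylsilyloxy)phenyl]methanolate (racemic) | COc1cc(C(O[Li])c2c(C(OC)OC)cc(OC)c(OCc3ccccc3)c2OC)ccc1O[Si](C(C)C)(C(C)C)C(C)C | intermediate
9 | [3-(benzyloxy)-6-(dimethoxymethyl)-2,4-dimethoxyphenyl][3-methoxy-4-(triisopropylsilyloxy)phenyl]methyl methyl ether (racemic) | COc1cc(C(OC)c2c(C(OC)OC)cc(OC)c(OCc3ccccc3)c2OC)ccc1O[Si](C(C)C)(C(C)C)C(C)C | intermediate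
10 | 4-(benzyloxy)-3,5-dimethoxy-2-{methoxy[3-methoxy-4-(triisopropylsilyloxy)phenyl]methyl}benzaldehyde | COc1cc(C(OC)c2c(C=O)cc(OC)c(OCc3ccccc3)c2OC)ccc1O[Si](C(C)C)(C(C)C)C(C)C | intermediate
11 | dimethyl succinate | COC(=O)CCC(=O)OC | starting material
12 | methyl 2-aryl-5-oxotetrahydrofuran-3-carboxylate (paraconate lactone, aryl = ring A of 10, stereoisomer mixture) | COC(=O)C1CC(=O)OC1c1cc(OC)c(OCc2ccccc2)c(OC)c1C(OC)c1ccc(O[Si](C(C)C)(C(C)C)C(C)C)c(OC)c1 | intermediate
13 | (E)-4-{4-(benzyloxy)-3,5-dimethoxy-2-[methoxy(3-methoxy-4-triisopropylsilyloxyphenyl)methyl]phenyl}-3-(methoxycarbonyl)but-3-enoic acid | COc1cc(C(OC)c2c(/C=C(\CC(=O)O)C(=O)OC)cc(OC)c(OCc3ccccc3)c2OC)ccc1O[Si](C(C)C)(C(C)C)C(C)C | intermediate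
14 | methyl (E)-2-(arylmethylidene)-4-hydroxybutanoate (aryl = ring A of 10) | COc1cc(C(OC)c2c(/C=C(\CCO)C(=O)OC)cc(OC)c(OCc3ccccc3)c2OC)ccc1O[Si](C(C)C)(C(C)C)C(C)C | intermediate
15 | methyl (E)-2-(arylmethylidene)-4-oxobutanoate, phenol silylated (aryl = ring A of 10) | COc1cc(C(OC)c2c(/C=C(\CC=O)C(=O)OC)cc(OC)c(OCc3ccccc3)c2OC)ccc1O[Si](C(C)C)(C(C)C)C(C)C | intermediate
16 | methyl (E)-2-{[4-(benzyloxy)-2-[(4-hydroxy-3-methoxyphenyl)(methoxy)methyl]-3,5-dimethoxyphenyl]methylidene}-4-oxobutanoate | COc1cc(C(OC)c2c(/C=C(\CC=O)C(=O)OC)cc(OC)c(OCc3ccccc3)c2OC)ccc1O | intermediate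
17 | methyl (E)-2-{[4-(benzyloxy)-3,5-dimethoxy-2-[(3-methoxy-4-oxocyclohexa-2,5-dien-1-ylidene)methyl]phenyl]methylidene}-4-oxobutanoate (para-quinone methide) | COC1=CC(=Cc2c(/C=C(\CC=O)C(=O)OC)cc(OC)c(OCc3ccccc3)c2OC)C=CC1=O | intermediate
18 | (E)-dienamine of 17 with (S)-2-[diphenyl(triethylsilyloxy)methyl]pyrrolidine | CC[Si](CC)(CC)OC(c1ccccc1)(c1ccccc1)[C@@H]1CCCN1/C=C/C(C(=O)OC)=C\c1cc(OC)c(OCc2ccccc2)c(OC)c1C=C1C=CC(=O)C(OC)=C1 | intermediate
19 | methyl (1R,2S)-7-(benzyloxy)-2-formyl-1-(4-hydroxy-3-methoxyphenyl)-6,8-dimethoxy-1,2-dihydronaphthalene-3-carboxylate (1,2-trans) | COc1cc([C@@H]2c3c(cc(OC)c(OCc4ccccc4)c3OC)C=C(C(=O)OC)[C@H]2C=O)ccc1O | intermediate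
20 | (1R,2S)-[7-(benzyloxy)-1-(4-hydroxy-3-methoxyphenyl)-6,8-dimethoxy-1,2-dihydronaphthalene-2,3-diyl]dimethanol | COc1cc([C@@H]2c3c(cc(OC)c(OCc4ccccc4)c3OC)C=C(CO)[C@H]2CO)ccc1O | intermediate
21 | (1R,2S,3S)-[7-(benzyloxy)-1-(4-hydroxy-3-methoxyphenyl)-6,8-dimethoxy-1,2,3,4-tetrahydronaphthalene-2,3-diyl]dimethanol | COc1cc([C@@H]2c3c(cc(OC)c(OCc4ccccc4)c3OC)C[C@H](CO)[C@H]2CO)ccc1O | intermediate
22 | (1R,2S,3S)-1-(4-hydroxy-3-methoxyphenyl)-2,3-bis(hydroxymethyl)-6,8-dimethoxy-1,2,3,4-tetrahydronaphthalen-7-ol | COc1cc([C@@H]2c3c(cc(OC)c(O)c3OC)C[C@H](CO)[C@H]2CO)ccc1O | target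

## Step count and risks

Total step count: 14. Longest linear sequence: 13 steps (steps 1–3 and 5–14, from syringaldehyde); step 4 is the one-step side branch from vanillin.

**Step 11 (key step).**
- What may go wrong: weak discrimination between the two faces of the methide in the ring-forming transition state, which would lower the enantiomeric purity at C1; racemic closure through the acid-catalysed dienol; drift of the product through enamine-mediated epimerization at C2 or migration of C3=C4 into conjugation with the aldehyde; and intermolecular capture of the methide.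
- Fallback (known chemistry, forming C1–C8a instead of C1–C2): it sets out from 2 (with 11 and 6) and rejoins the route at 21. Stobbe condensation of 2 with 11 (NaOMe, MeOH, reflux) should give (E)-4-[4-(benzyloxy)-3,5-dimethoxyphenyl]-3-(methoxycarbonyl)but-3-enoic acid F1. Rhodium-catalysed asymmetric hydrogenation ([Rh(cod)2]BF4, the Me-DuPhos enantiomer that delivers the S acid, H2, MeOH) should give (3S)-4-[4-(benzyloxy)-3,5-dimethoxyphenyl]-3-(methoxycarbonyl)butanoic acid F2. Reduction of the ester as the potassium carboxylate with Ca(BH4)2, then acid lactonization, should give (4S)-4-[4-(benzyloxy)-3,5-dimethoxybenzyl]dihydrofuran-2(3H)-one F3. Its lithium enolate (LiN(SiMe3)2, THF, −78 °C) should add to 6 anti to the benzyl group to give the trans aldol adduct F4 as a mixture of carbinol epimers. CF3CO2H in CH2Cl2 should ionize the carbinol, and ring A should close the C1–C8a bond by Friedel–Crafts alkylation with the aryl group trans to C2, giving the trans,trans-fused tetralin lactone F5. LiAlH4 should open the lactone to the silyl-protected diol F6, and Bu4NF should then give 21, which goes on to step 14.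

**Step 13 (directed hydrogenation).**
- What may go wrong: delivery of hydrogen to the wrong face because the in-plane C10 hydroxyl steers the metal as well as the C9 hydroxyl does, or stalling of the catalyst by chelation to the diol.

**Step 7 (Stobbe condensation).**
- What may go wrong: cleavage of the aryl silyl ether by alkoxide, sluggish aldol addition next to the bulky ortho diarylmethyl group, or incomplete ring opening of the paraconate.
- Fallback (olefination and alkene cleavage in place of condensation and redox adjustment): it sets out from 10 and rejoins at 15, which also bypasses steps 8 and 9. Alkylation of trimethyl phosphonoacetate with allyl bromide (NaH, THF) should give methyl 2-(dimethoxyphosphoryl)pent-4-enoate F7. Horner–Wadsworth–Emmons olefination of 10 with F7 (NaH, THF, 0 °C to rt) should give the methyl (E)-2-(arylmethylidene)pent-4-enoate F8, the minor Z isomer being removed. Lemieux–Johnson cleavage of the terminal alkene (OsO4 cat., NaIO4, 2,6-lutidine, dioxane/H2O), which should be much faster than attack on the hindered, electron-poor trisubstituted alkene, should give 15.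

## Further compounds

F1 | step 11 | (E)-4-[4-(benzyloxy)-3,5-dimethoxyphenyl]-3-(methoxycarbonyl)but-3-enoic acid | COC(=O)/C(CC(=O)O)=C/c1cc(OC)c(OCc2ccccc2)c(OC)c1
F2 | step 11 | (3S)-4-[4-(benzyloxy)-3,5-dimethoxyphenyl]-3-(methoxycarbonyl)butanoic acid | COc1cc(C[C@H](C(=O)OC)CC(=O)O)cc(OC)c1OCc1ccccc1
F3 | step 11 | (4S)-4-[4-(benzyloxy)-3,5-dimethoxybenzyl]dihydrofuran-2(3H)-one | COc1cc(C[C@@H]2COC(=O)C2)cc(OC)c1OCc1ccccc1
F4 | step 11 | (3R,4S)-4-[4-(benzyloxy)-3,5-dimethoxybenzyl]-3-{hydroxy[3-methoxy-4-(triisopropylsilyloxy)phenyl]methyl}dihydrofuran-2(3H)-one (carbinol epimers) | COc1cc(C(O)[C@@H]2C(=O)OC[C@H]2Cc2cc(OC)c(OCc3ccccc3)c(OC)c2)ccc1O[Si](C(C)C)(C(C)C)C(C)C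
F5 | step 11 | (1R,2S,3S)-7-(benzyloxy)-6,8-dimethoxy-1-[3-methoxy-4-(triisopropylsilyloxy)phenyl]tetralin-2,3-carbolactone (carbonyl on C2, CH2O on C3, trans,trans) | COc1cc([C@@H]2c3c(cc(OC)c(OCc4ccccc4)c3OC)C[C@@H]3COC(=O)[C@@H]23)ccc1O[Si](C(C)C)(C(C)C)C(C)C
F6 | step 11 | (1R,2S,3S)-[7-(benzyloxy)-6,8-dimethoxy-1-[3-methoxy-4-(triisopropylsilyloxy)phenyl]-1,2,3,4-tetrahydronaphthalene-2,3-diyl]dimethanol | COc1cc([C@@H]2c3c(cc(OC)c(OCc4ccccc4)c3OC)C[C@H](CO)[C@H]2CO)ccc1O[Si](C(C)C)(C(C)C)C(C)C
F7 | step 7 | methyl 2-(dimethoxyphosphoryl)pent-4-enoate | COC(=O)C(CC=C)P(=O)(OC)OC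
F8 | step 7 | methyl (E)-2-{[4-(benzyloxy)-3,5-dimethoxy-2-{methoxy[3-methoxy-4-(triisopropylsilyloxy)phenyl]methyl}phenyl]methylidene}pent-4-enoate | COc1cc(C(OC)c2c(/C=C(\CC=C)C(=O)OC)cc(OC)c(OCc3ccccc3)c2OC)ccc1O[Si](C(C)C)(C(C)C)C(C)C
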